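Ring A is cut across C2–C3 and C1–C6. Its C3–C6 segment, carrying the three adjacent bromines and the lone C6 hydrogen, comes from 3,4,5-tribromo-2-pyrone 4. C1 and C2 come from the ynol ether boronate 14, whose oxygen already bears ring B and whose boron stands in for the C1 hydroxyl. One thermal cycloaddition with loss of CO2 therefore assembles the hexasubstituted ring A with every substituent in place and no metal near the four C–Br bonds. The push–pull polarisation of the alkyne against the C6-electrophilic pyrone fixes the orientation. Oxidation of the C–B bond finishes the target.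

Key step: step 7

Assumption: 4-hydroxy-2H-pyran-2-one 1 is taken as a purchasable building block; the C4 bromine is derived from its C4 hydroxyl because C4 of a 2-pyrone is an electrophilic position that direct bromination does not reach.

Step 1
Reactants: 1 4-hydroxy-2H-pyran-2-one
Product: 3 3,5-dibromo-4-hydroxy-2H-pyran-2-one, via 3-bromo-4-hydroxy-2H-pyran-2-one 2 (not isolated)
Conditions: Br2 (2.2 equiv), AcOH, rt then 60 °C
Reagents that add atoms: bromine, BrBr
Why: Electrophilic bromination of a vinylogous acid, in which the 4-hydroxyl activates first C3 and then C5 of the enol-ether double bond (addition of bromine, loss of HBr), the only two nucleophilic ring positions.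

Step 2
Reactants: 3 3,5-dibromo-4-hydroxy-2H-pyran-2-one
Product: 4 3,4,5-tribromo-2H-pyran-2-one
Conditions: POBr3 (1.5 equiv), DMF (0.2 equiv), PhMe, 90 °C
Reagents that add atoms: phosphorus oxybromide, O=P(Br)(Br)Br
Why: Vilsmeier-type deoxybromination of a vinylogous carboxylic acid, in which the C4 oxygen is activated as a leaving group and bromide returns at the electrophilic C4 by addition–elimination, as in the conversion of 4-hydroxy-2-pyrones and 4-pyridones into their 4-bromo derivatives.

Step 3
Reactants: 5 2-bromophenol; 6 2,4,6-trivinylcyclotriboroxane–pyridine complex (0.67 equiv)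
Product: 7 1-bromo-2-(ethenyloxy)benzene (2-bromophenyl vinyl ether)
Conditions: Cu(OAc)2 (1.0 equiv), pyridine, 4 Å molecular sieves, CH2Cl2, air, rt
Reagents that add atoms: none
Why: Chan–Lam oxidative O-vinylation, in which aryloxide and vinyl group meet on copper and reductive elimination forms the C–O bond at room temperature, conditions under which an aryl bromide is inert.

Step 4
Reactants: 7 1-bromo-2-(ethenyloxy)benzene
Product: 9 (Z)-1-bromo-2-[(2-bromoethenyl)oxy]benzene, via 1-bromo-2-(1,2-dibromoethoxy)benzene 8 (not isolated)
Conditions: Br2 (1.0 equiv), CH2Cl2, −78 °C; then Et3N (3 equiv), −78 °C → 40 °C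
Reagents that add atoms: bromine, BrBr
Why: Bromination–dehydrobromination of an enol ether, in which bromine adds to the electron-rich double bond far faster than to the arene and the amine then removes the labile α-bromide as HBr, which should give mainly the (Z)-β-bromovinyl ether as in the classical route to alkoxy- and aryloxyacetylenes.

Step 5
Reactants: 9 (Z)-1-bromo-2-[(2-bromoethenyl)oxy]benzene
Product: 10 1-bromo-2-(ethynyloxy)benzene
Conditions: KOtBu (1.5 equiv), THF, −40 → 0 °C; pH 7 phosphate buffer; used without storage
Reagents that add atoms: none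
Why: E2 dehydrobromination, since in the (Z)-isomer the hydrogen on the oxygen-bearing carbon is anti to bromine, and tert-butoxide causes neither halogen–metal exchange nor aryne formation at the aryl bromide.

Step 6
Reactants: 10 1-bromo-2-(ethynyloxy)benzene; 11 2-isopropoxy-4,4,5,5-tetramethyl-1,3,2-dioxaborolane
Product: 14 2-[(2-bromophenoxy)ethynyl]-4,4,5,5-tetramethyl-1,3,2-dioxaborolane, via the bromomagnesium acetylide 12 (not isolated), via the isopropoxyborate ate complex 13 (not isolated)
Conditions: EtMgBr (1.05 equiv), THF, 0 °C; 11 (1.1 equiv), −78 °C → rt; HCl in Et2O (1.05 equiv), −78 °C → rt; filtration under argon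
Reagents that add atoms: none
Why: Acetylide borylation, in which the Grignard reagent deprotonates the terminal ynol ether without touching the aryl bromide, the acetylide adds to the alkoxyborolane, and one equivalent of anhydrous HCl collapses the ate complex to the alkynylboronate.

Step 7
Reactants: 4 3,4,5-tribromo-2H-pyran-2-one; 14 2-[(2-bromophenoxy)ethynyl]-4,4,5,5-tetramethyl-1,3,2-dioxaborolane
Product: 16 2-[3,4,5-tribromo-2-(2-bromophenoxy)phenyl]-4,4,5,5-tetramethyl-1,3,2-dioxaborolane, via the bridged lactone 15 (not isolated)
Conditions: 14 (1.5 equiv), BHT (cat.), PhMe, sealed tube, 120 °C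
Reagents that add atoms: none
Why: The electron-poor diene of 4 (pyrone C3–C6, lowered in energy by the lactone carbonyl and three bromines) and the electron-rich triple bond of 14 combine in a thermal, concerted but asynchronous inverse-electron-demand [4+2] cycloaddition to the bridged lactone 15, which loses CO2 by retro-[4+2] cycloreversion at the same temperature and aromatises. The closest known reaction type is the cycloaddition–decarboxylation of 2-pyrones with alkynylboronates to give arylboronates, together with that of halo-2-pyrones with enol ethers. Ring A is closed by intermolecular [4+2] annulation, the bonds C2–C3 and C1–C6 forming in one operation and pyrone C3–C6 becoming ring A C3–C6. No stereocenter remains, since both bridgeheads of 15 become aromatic carbons. The step needs one regiochemistry: the boron-bearing alkyne carbon is β to the oxygen donor and α to the boron acceptor and is therefore the nucleophilic terminus, which bonds to pyrone C6, the δ-carbon of the dienoate and the only unhindered diene terminus, so the aryloxy carbon is delivered to C3. The aryl ether has no β-hydrogen for retro-ene loss to a ketene and no metal is present, so the ynol ether and all four C–Br bonds should survive the heating.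

Step 8
Reactants: 16 2-[3,4,5-tribromo-2-(2-bromophenoxy)phenyl]-4,4,5,5-tetramethyl-1,3,2-dioxaborolane
Product: 17 3,4,5-tribromo-2-(2-bromophenoxy)phenol
Conditions: 30% aq. H2O2, NaOH, THF/H2O, 0 °C → rt; then 1 M HCl
Reagents that add atoms: hydrogen peroxide, OO
Why: Boronate oxidation, in which hydroperoxide adds to boron, the aryl group migrates from boron to oxygen with ipso specificity and the borate is hydrolysed in the same pot, leaving the aryl bromides and the diaryl ether unchanged.

Compound list
1 | 4-hydroxy-2H-pyran-2-one | O=C1C=C(O)C=CO1 | starting material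
2 | 3-bromo-4-hydroxy-2H-pyran-2-one (not isolated) | O=C1OC=CC(O)=C1Br | intermediate
3 | 3,5-dibromo-4-hydroxy-2H-pyran-2-one | O=C1OC=C(Br)C(O)=C1Br | intermediate
4 | 3,4,5-tribromo-2H-pyran-2-one | O=C1OC=C(Br)C(Br)=C1Br | intermediate
5 | 2-bromophenol | Oc1ccccc1Br | starting material
6 | 2,4,6-trivinylcyclotriboroxane–pyridine complex | C=CB1OB(C=C)OB(C=C)O1.c1ccncc1 | starting material
7 | 1-bromo-2-(ethenyloxy)benzene | C=COc1ccccc1Br | intermediate
8 | 1-bromo-2-(1,2-dibromoethoxy)benzene (racemic, not isolated) | BrCC(Br)Oc1ccccc1Br | intermediate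
9 | (Z)-1-bromo-2-[(2-bromoethenyl)oxy]benzene | Br/C=C\Oc1ccccc1Br | intermediate
10 | 1-bromo-2-(ethynyloxy)benzene | C#COc1ccccc1Br | intermediate
11 | 2-isopropoxy-4,4,5,5-tetramethyl-1,3,2-dioxaborolane | CC(C)OB1OC(C)(C)C(C)(C)O1 | starting material
12 | [(2-bromophenoxy)ethynyl]magnesium bromide (not isolated) | Br[Mg]C#COc1ccccc1Br | intermediate
13 | bromomagnesium [(2-bromophenoxy)ethynyl](isopropoxy)(pinacolato)borate (not isolated) | CC(C)O[B-]1(C#COc2ccccc2Br)OC(C)(C)C(C)(C)O1.[Mg+]Br | intermediate
14 | 2-[(2-bromophenoxy)ethynyl]-4,4,5,5-tetramethyl-1,3,2-dioxaborolane | CC1(C)OB(OC1(C)C)C#COc1ccccc1Br | intermediate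
15 | 4,7,8-tribromo-5-(2-bromophenoxy)-6-(4,4,5,5-tetramethyl-1,3,2-dioxaborolan-2-yl)-2-oxabicyclo[2.2.2]octa-5,7-dien-3-one (racemic, not isolated) | O=C1OC2C(Br)=C(Br)C1(Br)C(Oc1ccccc1Br)=C2B1OC(C)(C)C(C)(C)O1 | intermediate
16 | 2-[3,4,5-tribromo-2-(2-bromophenoxy)phenyl]-4,4,5,5-tetramethyl-1,3,2-dioxaborolane | CC1(C)OB(OC1(C)C)c1cc(Br)c(Br)c(Br)c1Oc1ccccc1Br | intermediate
17 | 3,4,5-tribromo-2-(2-bromophenoxy)phenol | Oc1cc(Br)c(Br)c(Br)c1Oc1ccccc1Br | target

Total step count: 8
Longest linear sequence: 6 steps (steps 3, 4, 5, 6, 7, 8, from 5 to 17)

Steps most likely to fail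

Step 7. The boron-capped ynol ether may be used up by protodeboronation or self-condensation before the crowded trihalogenated diene has reacted, so that longer heating erodes material instead of giving adduct. The fallback replaces boron by silicon as the latent hydroxyl; it sets out from 10 (with 4) and returns at 17. Compound 10 is deprotonated with EtMgBr to 12 and quenched with chlorodimethylsilane to give [(2-bromophenoxy)ethynyl]dimethylsilane F1, a hydrolytically and thermally robust ynol ether with the same polarisation. Heating F1 with 4 in toluene should give, through the bridged lactone 4,7,8-tribromo-5-(2-bromophenoxy)-6-(dimethylsilyl)-2-oxabicyclo[2.2.2]octa-5,7-dien-3-one F2 and loss of CO2, the arylsilane [3,4,5-tribromo-2-(2-bromophenoxy)phenyl]dimethylsilane F3. Tamao–Fleming oxidation of the aryl hydrosilane (KF, KHCO3, 30% H2O2, THF/MeOH, rt) then gives 17 directly.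

Step 6. Collapse of the ate complex with acid may add HCl across the electron-rich triple bond or cleave the alkynyl–boron bond. The fallback uses an aminoborane, so that no ate complex and no acid are involved; it sets out from 10 and returns at 14. The acetylide 12, made as before, is treated with ClB(NiPr2)2 to give 1-[(2-bromophenoxy)ethynyl]-N,N,N',N'-tetraisopropylboranediamine F4, and the magnesium salt is filtered off. Exchange with pinacol in toluene (rt → 50 °C) releases diisopropylamine and gives 14.

Step 2. The flanking bromines make the C4 oxygen a poor nucleophile towards phosphorus, so activation may stay incomplete, or the pyrone ring may be opened by HBr at the temperature needed. The fallback separates activation from substitution; it sets out from 3 and returns at 4. Treatment of 3 with Tf2O and pyridine (CH2Cl2, −78 → 0 °C) gives 3,5-dibromo-2-oxo-2H-pyran-4-yl trifluoromethanesulfonate F5. LiBr in acetone at rt then displaces the sulfonate by addition–elimination at C4 and gives 4.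

Further compounds
F1 | step 7 | [(2-bromophenoxy)ethynyl]dimethylsilane | C[SiH](C)C#COc1ccccc1Br
F2 | step 7 | 4,7,8-tribromo-5-(2-bromophenoxy)-6-(dimethylsilyl)-2-oxabicyclo[2.2.2]octa-5,7-dien-3-one (racemic) | O=C1OC2C(Br)=C(Br)C1(Br)C(Oc1ccccc1Br)=C2[SiH](C)C
F3 | step 7 | [3,4,5-tribromo-2-(2-bromophenoxy)phenyl]dimethylsilane | C[SiH](C)c1cc(Br)c(Br)c(Br)c1Oc1ccccc1Br
F4 | step 6 | 1-[(2-bromophenoxy)ethynyl]-N,N,N',N'-tetraisopropylboranediamine | CC(C)N(C(C)C)B(C#COc1ccccc1Br)N(C(C)C)C(C)C
F5 | step 2 | 3,5-dibromo-2-oxo-2H-pyran-4-yl trifluoromethanesulfonate | O=C1OC=C(Br)C(OS(=O)(=O)C(F)(F)F)=C1Br
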